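The earlier runs and the new flask were generated by integration on assumed constants; scatter was added.

At the time of reading, 12 min, the blue run had lost 32.9% of its electrophile and the red run 39.5%, so 2.05 times the nucleophile had bought 1.20 times the conversion.

in all of them: electrophile 0.10 M
- blue: nucleophile 0.19 M; solid base 0.12 M; run made earlier
- red: nucleophile 0.39 M; solid base 0.12 M; run made earlier
- north: nucleophile 0.220 M; solid base 0.120 M; time 12 min
- west: nucleophile 0.150 M; solid base 0.120 M; time 12 min
- north-east: nucleophile 0.340 M; solid base 0.120 M; time 12 min

| run | time / min | electrophile / % | target / % |
|---|---|---|---|
| blue | 1.50 | 81.3 | 18.6 |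
| blue | 3.00 | 77.5 | 22.6 |
| blue | 5.00 | 74.5 | 26.3 |
| blue | 6.00 | 73.5 | 26.5 |
| blue | 8.00 | 71.7 | 28.4 |
| blue | 10.0 | 70.2 | 31.2 |
| blue | 12.0 | 67.1 | 32.2 |
| red | 1.00 | 78.0 | 22.2 |
| red | 1.33 | 75.9 | 24.1 |
| red | 2.00 | 72.8 | 26.4 |
| red | 3.00 | 71.1 | 28.8 |
| red | 5.00 | 68.4 | 32.3 |
| red | 8.00 | 63.9 | 35.1 |
| red | 12.0 | 60.5 | 38.9 |

(standard deviation of a reading: 0.5 percentage points)

- solid base is a solid; its amount is given per volume of the solution
- what was read earlier has a scatter of 0.5 percentage points, one standard deviation
- at the start none of the solid base is in solution

* part of the electrophile that has reacted at the end, north
* part of the electrophile that has reacted at the end, west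
* part of the electrophile that has reacted at the end, north-east
* what raising the concentration of nucleophile from its lowest to its highest value here does to the part of the electrophile that has reacted (changes below 5 percentage points count as none) (it rises / it falls / no change)

My first estimate was a straight line through those two conversions, which put west at 31.6%, but the same line stood at 26.6% with no nucleophile at all, so it was the weak link.

To reforge it I compared rates within the blue run: the electrophile went 11.8 times as fast in the first 1.50 min as after 5.00 min, although 74.5% of it still stood at that time. The blue charge of nucleophile, 0.19 M, was more than the 0.0255 M of electrophile consumed by then, so I supposed that free nucleophile was vanishing by another road, faster the more there was. I took that loss to go with the square of the nucleophile and to run well ahead of the reaction with electrophile, and on that supposition, at fixed time and other charges, conversion grows roughly with the logarithm of the nucleophile charge.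

I therefore named G the gain in conversion per unit of ln(nucleophile charge), at fixed time and other charges, and read it from the two runs as 9.2 percentage points. Counted from blue, G gave 34.2% for north, 30.7% for west and 38.2% for north-east. From west to north-east that is a rise of 7.5 points, above the 5 points that counts.

The forecast stood at 34% for north, 30.7% for west and 38% for north-east, with the verdict it rises, on the ground that “the burst grows with nucleophile”. Mine lay a little above it at north and north-east.

The simulation gave 33.7% for north, 29.9% for west and 38.0% for north-east: it rises, by 8.2 points.

    electrophile + nucleophile → acid set free + target (k = 2.31 M⁻¹ min⁻¹)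
    nucleophile + acid set free ⇌ protonated nucleophile, settled at all times (K = 2900 M⁻¹)
    acid set free + free base ⇌ salt of the base (K = 16000 M⁻¹, k = 98.8 M⁻¹ min⁻¹)
    2 nucleophile → self-condensation product (k = 8.74 M⁻¹ min⁻¹)
    solid base ⇌ free base, rate k5*(cs5 - [free base]) while solid is left; crystals form when [free base] > cs5 (solubility = 0.0640 M, k = 0.144 min⁻¹)

North-east kept 1.84% of its nucleophile free at the end, and the same flask without the loss to self-condensation product reached 99.2%, so that loss is the main reason for the conversion missing there. Between west and north-east the flasks themselves show a G of 10 points. Carried from west down to 0.037 M of nucleophile, the G read from the runs gives 17.0%; that flask, otherwise charged as west, reached 16.1%.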